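**Retrosynthetic overview**

- The target is a cis-fused drim-8-ene (H on C5 and CH3 on C10 on the same face) whose C9 carries a 2-sulfooxy-3-hydroxy-5-(hydroxymethyl)benzyl group. The last disconnections are the O–sulfate bond and C9–C11, the latter by Negishi coupling of a C9 enol triflate with an arylmethylzinc chloride made from 5-bromovanillin.
- Ring B (C5–C10) is opened at C7=C8 by ring-closing metathesis of a C5 allyl group with a C9 2-propenyl ketone. The C1 oxygen is removed through an enol triflate.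
- The strategy rests on ring A: C5 (H, next to the C4 gem-dimethyl) and quaternary C10 (CH3 and C9) are the β- and α-carbons of methyl 3,3-dimethyl-6-oxocyclohex-1-ene-1-carboxylate (ester carbon = C9, ketone = C1). Conjugate allylation and enolate methylation form C5–C6 and C10–CH3.
- Ring order: ring A is bought as 4,4-dimethylcyclohexanone, ring B is closed by metathesis, and the arene is attached afterwards.

Key step: step 3

Assumption: the (R,R)-tert-butyl-bis(oxazoline) ligand is taken to give the (R) centre at the allylated carbon (its enantiomer is used if the sense of induction is the reverse); sulfated intermediates are carried as sodium salts and the hydrogen sulfate drawn for the target is set free in the last operation.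

**Route**

Step 1
Reactants: 1 4,4-dimethylcyclohexanone; 2 dimethyl carbonate
Product: 3 methyl 5,5-dimethyl-2-oxocyclohexane-1-carboxylate
Conditions: NaH (2.2 equiv), 2 (3 equiv), THF, reflux; aq HCl work-up
Reagents that add atoms: none
Why: Crossed Claisen C-acylation of the ketone enolate by the carbonate is driven by deprotonation of the β-keto ester, and the two α-positions of the symmetrical ketone are equivalent.

Step 2
Reactants: 3 methyl 5,5-dimethyl-2-oxocyclohexane-1-carboxylate
Product: 6 methyl 3,3-dimethyl-6-oxocyclohex-1-ene-1-carboxylate, via α-phenylselanyl keto ester 4 (not isolated), via selenoxide 5 (not isolated)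
Conditions: PhSeCl, pyridine, CH2Cl2, 0 °C; then 30% H2O2, 0 °C → rt
Reagents that add atoms: none
Why: Selenenylation of the enolised β-keto ester and syn-elimination of the selenoxide (selenoxide dehydrogenation) can place the alkene only toward the ring CH2, and the adjacent C(CH3)2 prevents dienol formation or aromatisation.

Step 3
Reactants: 6 methyl 3,3-dimethyl-6-oxocyclohex-1-ene-1-carboxylate; 7 allyltrimethylsilane; 8 iodomethane
Product: 10 methyl (1R,2R)-1,3,3-trimethyl-6-oxo-2-(prop-2-en-1-yl)cyclohexane-1-carboxylate (methyl trans to allyl), via silyl enol ether 9 (not isolated)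
Conditions: Cu(OTf)2 (10 mol%), (R,R)-t-Bu-box [2,2′-(propane-2,2-diyl)bis((4R)-4-tert-butyl-4,5-dihydrooxazole)] (11 mol%), 7 (2 equiv), 4 Å MS, CH2Cl2, −78 → −20 °C; then 8 (5 equiv), Bu4NF (1.2 equiv, THF), −20 °C → rt
Reagents that add atoms: none
Why: The 1,3-dicarbonyl unit of 6 binds the divalent copper centre of the Cu(OTf)2–bis(oxazoline) complex as a chelate, which activates the alkene and shields one face, so 7 attacks the β-carbon (C5) through an open transition state and the β-silyl cation passes its silyl group to the enolate oxygen to give 9 and free the catalyst; fluoride then unmasks the ammonium enolate, which MeI alkylates on carbon (C10). The closest known reaction type is the copper–bis(oxazoline)-catalysed enantioselective Hosomi–Sakurai conjugate allylation of cyclic alkylidene β-keto esters, joined to the fluoride-mediated C-alkylation of a β-keto ester silyl enol ether. No ring is closed: the step forms C5–C6 and C10–CH3 on the existing ring A. C5 is set by the ligand-controlled face of attack on the chelate, and C10 by approach of MeI to the enolate face anti to the pseudoaxial allyl group on the neighbouring carbon, which leaves methyl trans to allyl and the ester carbon C9 cis to C6, as the later cis ring fusion requires. The step needs 1,4- over 1,2-addition (two-point binding and the soft allylsilane secure it), C- over O-methylation (soft iodide electrophile on a stabilised enolate) and a single alkylation site (C10 is the only carbon between the carbonyls and becomes quaternary); the C4 gem-dimethyl group keeps 6 from tautomerising to a dienol.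

Step 4
Reactants: 10 methyl (1R,2R)-1,3,3-trimethyl-6-oxo-2-(prop-2-en-1-yl)cyclohexane-1-carboxylate
Product: 11 methyl (1R,6R)-1,5,5-trimethyl-6-(prop-2-en-1-yl)-2-[(trifluoromethanesulfonyl)oxy]cyclohex-2-ene-1-carboxylate
Conditions: KN(SiMe3)2, THF, −78 °C; PhNTf2, −78 → 0 °C
Reagents that add atoms: N-phenylbis(trifluoromethanesulfonimide), O=S(=O)(N(c1ccccc1)S(=O)(=O)C(F)(F)F)C(F)(F)F
Why: The ketone can enolise only toward its CH2 because the other α-carbon is quaternary, so deprotonation and O-sulfonylation should give one enol triflate without touching either stereocentre.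

Step 5
Reactants: 11 methyl (1R,6R)-1,5,5-trimethyl-6-(prop-2-en-1-yl)-2-[(trifluoromethanesulfonyl)oxy]cyclohex-2-ene-1-carboxylate
Product: 12 methyl (1S,6R)-1,5,5-trimethyl-6-(prop-2-en-1-yl)cyclohex-2-ene-1-carboxylate
Conditions: Pd(OAc)2 (5 mol%), PPh3, n-Bu3N, HCO2H, DMF, 60 °C
Reagents that add atoms: none
Why: Palladium-catalysed formate reduction of the enol triflate (oxidative addition to zerovalent palladium, formate exchange, decarboxylation, reductive elimination) replaces OTf by H and leaves the C1=C2 alkene, while cyclisation onto the allyl group would need a bridgehead alkene and is not expected (the descriptor at C1 changes by priority only).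

Step 6
Reactants: 12 methyl (1S,6R)-1,5,5-trimethyl-6-(prop-2-en-1-yl)cyclohex-2-ene-1-carboxylate
Product: 13 [(1S,6R)-1,5,5-trimethyl-6-(prop-2-en-1-yl)cyclohex-2-en-1-yl]methanol
Conditions: LiAlH4, Et2O, 0 °C → rt
Reagents that add atoms: none
Why: Hydride reduction takes the hindered neopentyl-type ester to the primary alcohol and leaves the two isolated alkenes alone.

Step 7
Reactants: 13 [(1S,6R)-1,5,5-trimethyl-6-(prop-2-en-1-yl)cyclohex-2-en-1-yl]methanol
Product: 14 (1S,6R)-1,5,5-trimethyl-6-(prop-2-en-1-yl)cyclohex-2-ene-1-carbaldehyde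
Conditions: Dess–Martin periodinane, CH2Cl2, rt
Reagents that add atoms: none
Why: Dess–Martin oxidation gives the aldehyde, which has no α-hydrogen and so cannot epimerise or over-oxidise under these conditions.

Step 8
Reactants: 14 (1S,6R)-1,5,5-trimethyl-6-(prop-2-en-1-yl)cyclohex-2-ene-1-carbaldehyde
Product: 15 2-methyl-1-[(1S,6R)-1,5,5-trimethyl-6-(prop-2-en-1-yl)cyclohex-2-en-1-yl]prop-2-en-1-ol (both carbinol epimers)
Conditions: CH2=C(CH3)MgBr, THF, −78 → 0 °C; H2O
Reagents that add atoms: isopropenylmagnesium bromide, CC(=C)[Mg]Br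
Why: Grignard 1,2-addition to the non-enolisable aldehyde brings in C8 and its methyl group, and the new carbinol centre need not be controlled because the next step oxidises it.

Step 9
Reactants: 15 2-methyl-1-[(1S,6R)-1,5,5-trimethyl-6-(prop-2-en-1-yl)cyclohex-2-en-1-yl]prop-2-en-1-ol
Product: 16 2-methyl-1-[(1S,6R)-1,5,5-trimethyl-6-(prop-2-en-1-yl)cyclohex-2-en-1-yl]prop-2-en-1-one
Conditions: Dess–Martin periodinane, CH2Cl2, rt
Reagents that add atoms: none
Why: Dess–Martin oxidation of the allylic alcohol gives the 2-propenyl ketone, whose quaternary neighbour leaves it no enolisable position.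

Step 10
Reactants: 16 2-methyl-1-[(1S,6R)-1,5,5-trimethyl-6-(prop-2-en-1-yl)cyclohex-2-en-1-yl]prop-2-en-1-one
Product: 17 (4aR,8aS)-2,5,5,8a-tetramethyl-4a,5,6,8a-tetrahydronaphthalen-1(4H)-one
Conditions: second-generation Grubbs catalyst (5 mol%), toluene, 80 °C
Reagents that add atoms: none
Why: Ring-closing metathesis of the terminal allyl alkene with the 1,1-disubstituted enone alkene, which sit on the same face of ring A, closes the six-membered ring B at C7=C8 with loss of ethene and gives the cis ring fusion, while the unstrained ring A alkene should stay out of the reaction.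

Step 11
Reactants: 17 (4aR,8aS)-2,5,5,8a-tetramethyl-4a,5,6,8a-tetrahydronaphthalen-1(4H)-one
Product: 19 (4aR,8aS)-2,5,5,8a-tetramethyl-3,4,4a,5,6,8a-hexahydronaphthalen-1-yl trifluoromethanesulfonate, via lithium enolate 18 (not isolated)
Conditions: LiBH(s-Bu)3, THF, −78 °C; then Comins' reagent, −78 → 0 °C
Reagents that add atoms: N-(5-chloropyridin-2-yl)bis(trifluoromethanesulfonimide), O=S(=O)(N(c1ccc(Cl)cn1)S(=O)(=O)C(F)(F)F)C(F)(F)F
Why: Conjugate hydride addition to the β-unsubstituted enone (the carbonyl beside the quaternary carbon is too hindered for 1,2-attack) gives the regiodefined enolate, and O-sulfonylation then fixes the tetrasubstituted C8=C9 enol triflate (reductive triflation).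

Step 12
Reactants: 20 5-bromovanillin (3-bromo-4-hydroxy-5-methoxybenzaldehyde)
Product: 21 3-bromo-4,5-dihydroxybenzaldehyde
Conditions: AlCl3, pyridine, CH2Cl2, reflux; aq HCl
Reagents that add atoms: none
Why: The aluminium chelate of the guaiacol unit activates the methyl ether for demethylation by pyridine (Lewis-acid ether cleavage), and the aryl bromide and aldehyde are untouched.

Step 13
Reactants: 21 3-bromo-4,5-dihydroxybenzaldehyde
Product: 22 3-bromo-5-hydroxy-4-(methoxymethoxy)benzaldehyde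
Conditions: MOMCl (1.05 equiv), i-Pr2NEt (1.1 equiv), CH2Cl2/DMF, 0 °C
Reagents that add atoms: chloromethyl methyl ether, COCCl
Why: The hydroxyl para to the formyl group and ortho to bromine is the more acidic one, so with one equivalent of base its phenoxide should be the one alkylated by the small reactive chloride (regioselective Williamson etherification).

Step 14
Reactants: 22 3-bromo-5-hydroxy-4-(methoxymethoxy)benzaldehyde
Product: 23 3-(benzyloxy)-5-bromo-4-(methoxymethoxy)benzaldehyde
Conditions: BnBr, K2CO3, DMF, rt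
Reagents that add atoms: benzyl bromide, BrCc1ccccc1
Why: Williamson benzylation of the one remaining phenol gives an ether that cannot migrate to the neighbouring oxygen later.

Step 15
Reactants: 23 3-(benzyloxy)-5-bromo-4-(methoxymethoxy)benzaldehyde
Product: 24 2-[3-(benzyloxy)-5-bromo-4-(methoxymethoxy)phenyl]-1,3-dioxolane
Conditions: Me3SiOCH2CH2OSiMe3, Me3SiOTf (cat.), CH2Cl2, −78 °C; pyridine quench
Reagents that add atoms: 1,2-bis(trimethylsilyloxy)ethane, C[Si](C)(C)OCCO[Si](C)(C)C
Why: Silyl-triflate-catalysed acetalisation with the bis-silyl glycol (Noyori conditions) is fast for an electron-rich aryl aldehyde at low temperature, where the aryl MOM ether should survive.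

Step 16
Reactants: 24 2-[3-(benzyloxy)-5-bromo-4-(methoxymethoxy)phenyl]-1,3-dioxolane
Product: 26 3-(benzyloxy)-5-(1,3-dioxolan-2-yl)-2-(methoxymethoxy)benzaldehyde, via aryllithium 25 (not isolated)
Conditions: n-BuLi, THF, −78 °C; DMF, −78 → 0 °C; H2O
Reagents that add atoms: N,N-dimethylformamide, CN(C)C=O
Why: Bromine–lithium exchange is faster than any deprotonation at −78 °C and gives an aryllithium stabilised by the ortho MOM oxygen, which DMF formylates at the carbon that becomes C11.

Step 17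
Reactants: 26 3-(benzyloxy)-5-(1,3-dioxolan-2-yl)-2-(methoxymethoxy)benzaldehyde
Product: 27 [3-(benzyloxy)-5-(1,3-dioxolan-2-yl)-2-(methoxymethoxy)phenyl]methanol
Conditions: NaBH4, MeOH/THF, 0 °C
Reagents that add atoms: none
Why: Borohydride reduces the free aldehyde to the benzylic alcohol, and the masked aldehyde stays protected as its acetal.

Step 18
Reactants: 27 [3-(benzyloxy)-5-(1,3-dioxolan-2-yl)-2-(methoxymethoxy)phenyl]methanol
Product: 29 2-[3-(benzyloxy)-5-(chloromethyl)-4-(methoxymethoxy)phenyl]-1,3-dioxolane, via benzylic mesylate 28 (not isolated)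
Conditions: MsCl, Et3N, CH2Cl2, 0 °C; then LiCl, DMF, rt
Reagents that add atoms: lithium chloride, [Li+].[Cl-]
Why: Mesylation and SN2 displacement by chloride under basic conditions give the benzylic chloride without acid, so the acetal and the MOM ether are kept.

Step 19
Reactants: 29 2-[3-(benzyloxy)-5-(chloromethyl)-4-(methoxymethoxy)phenyl]-1,3-dioxolane
Product: 30 {[3-(benzyloxy)-5-(1,3-dioxolan-2-yl)-2-(methoxymethoxy)phenyl]methyl}zinc chloride (THF solution, LiCl complex)
Conditions: Zn dust (activated with BrCH2CH2Br and Me3SiCl), LiCl, THF, 25 °C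
Reagents that add atoms: zinc, [Zn]
Why: LiCl-assisted insertion of zinc into a benzylic chloride gives the benzylzinc reagent with little Wurtz coupling, and the reagent tolerates ethers and acetals.

Step 20
Reactants: 19 (4aR,8aS)-2,5,5,8a-tetramethyl-3,4,4a,5,6,8a-hexahydronaphthalen-1-yl trifluoromethanesulfonate; 30 {[3-(benzyloxy)-5-(1,3-dioxolan-2-yl)-2-(methoxymethoxy)phenyl]methyl}zinc chloride
Product: 31 2-[3-(benzyloxy)-4-(methoxymethoxy)-5-{[(4aR,8aS)-2,5,5,8a-tetramethyl-3,4,4a,5,6,8a-hexahydronaphthalen-1-yl]methyl}phenyl]-1,3-dioxolane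
Conditions: Pd(OAc)2 (5 mol%), SPhos (10 mol%), 30 (1.5 equiv), THF, 25 → 50 °C
Reagents that add atoms: none
Why: Negishi coupling (oxidative addition of zerovalent palladium into the enol triflate, transmetalation from benzylzinc, reductive elimination) forms C9–C11 with the alkene fixed at C8=C9, and the bulky electron-rich biarylphosphine is chosen for the hindered triflate.

Step 21
Reactants: 31 2-[3-(benzyloxy)-4-(methoxymethoxy)-5-{[(4aR,8aS)-2,5,5,8a-tetramethyl-3,4,4a,5,6,8a-hexahydronaphthalen-1-yl]methyl}phenyl]-1,3-dioxolane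
Product: 32 2-[3-(benzyloxy)-4-(methoxymethoxy)-5-{[(4aR,8aS)-2,5,5,8a-tetramethyl-3,4,4a,5,6,7,8,8a-octahydronaphthalen-1-yl]methyl}phenyl]-1,3-dioxolane
Conditions: 2-nitrobenzenesulfonylhydrazide (excess, in portions), Et3N, CH2Cl2, rt
Reagents that add atoms: none
Why: Diimide made in the flask transfers H2 in a concerted syn fashion to the cis-disubstituted C1=C2 alkene and is far slower on the tetrasubstituted C8=C9 alkene, and the basic non-aqueous medium spares the benzyl ether, the MOM ether and the acetal.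

Step 22
Reactants: 32 2-[3-(benzyloxy)-4-(methoxymethoxy)-5-{[(4aR,8aS)-2,5,5,8a-tetramethyl-3,4,4a,5,6,7,8,8a-octahydronaphthalen-1-yl]methyl}phenyl]-1,3-dioxolane
Product: 33 3-(benzyloxy)-4-hydroxy-5-{[(4aR,8aS)-2,5,5,8a-tetramethyl-3,4,4a,5,6,7,8,8a-octahydronaphthalen-1-yl]methyl}benzaldehyde
Conditions: 3 M aq HCl, THF, 45 °C
Reagents that add atoms: water, O
Why: Acid hydrolysis removes the dioxolane and the aryl MOM ether together and frees only the oxygen that is to be sulfated, and the para-formyl group makes that phenol a poor nucleophile, which should hold back acid-catalysed cyclisation onto the C8=C9 alkene.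

Step 23
Reactants: 33 3-(benzyloxy)-4-hydroxy-5-{[(4aR,8aS)-2,5,5,8a-tetramethyl-3,4,4a,5,6,7,8,8a-octahydronaphthalen-1-yl]methyl}benzaldehyde
Product: 35 sodium 2-(benzyloxy)-4-formyl-6-{[(4aR,8aS)-2,5,5,8a-tetramethyl-3,4,4a,5,6,7,8,8a-octahydronaphthalen-1-yl]methyl}phenyl sulfate, via pyridinium sulfate 34 (not isolated)
Conditions: SO3·pyridine (5 equiv), pyridine, 45 °C; then aq NaHCO3
Reagents that add atoms: sulfur trioxide–pyridine complex, O=S(=O)=O.c1ccncc1; sodium hydrogen carbonate, [Na+].OC([O-])=O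
Why: O-sulfation with the sulfur trioxide–amine complex meets a single free hydroxyl, so the regiochemistry follows from the protecting-group pattern, and the aryl sulfate is kept as its base-stable sodium salt.

Step 24
Reactants: 35 sodium 2-(benzyloxy)-4-formyl-6-{[(4aR,8aS)-2,5,5,8a-tetramethyl-3,4,4a,5,6,7,8,8a-octahydronaphthalen-1-yl]methyl}phenyl sulfate
Product: 36 sodium 2-(benzyloxy)-4-(hydroxymethyl)-6-{[(4aR,8aS)-2,5,5,8a-tetramethyl-3,4,4a,5,6,7,8,8a-octahydronaphthalen-1-yl]methyl}phenyl sulfate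
Conditions: NaBH4, MeOH, 0 °C
Reagents that add atoms: none
Why: Borohydride reduces the aryl aldehyde to the benzylic alcohol in a neutral to basic medium in which the sulfate monoester anion is inert.

Step 25
Reactants: 36 sodium 2-(benzyloxy)-4-(hydroxymethyl)-6-{[(4aR,8aS)-2,5,5,8a-tetramethyl-3,4,4a,5,6,7,8,8a-octahydronaphthalen-1-yl]methyl}phenyl sulfate
Product: 38 2-hydroxy-4-(hydroxymethyl)-6-{[(4aR,8aS)-2,5,5,8a-tetramethyl-3,4,4a,5,6,7,8,8a-octahydronaphthalen-1-yl]methyl}phenyl hydrogen sulfate (target), via sodium salt 37 (not isolated)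
Conditions: H2 (1 atm), Pd/C, MeOH, NaHCO3 (cat.), rt, filter; then HCl (1.0 equiv, aq), 0 °C, C18 desalting, lyophilise
Reagents that add atoms: none
Why: Hydrogenolysis of an aryl benzyl ether over Pd/C is fast under neutral conditions, where the tetrasubstituted alkene, the sulfate salt and the benzylic alcohol (para to the electron-poor sulfate oxygen) should persist, and one equivalent of acid in the cold then gives the hydrogen sulfate.

**Compound list**

1 | 4,4-dimethylcyclohexanone | CC1(C)CCC(=O)CC1 | starting material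
2 | dimethyl carbonate | COC(=O)OC | starting material
3 | methyl 5,5-dimethyl-2-oxocyclohexane-1-carboxylate | COC(=O)C1CC(C)(C)CCC1=O | intermediate
4 | methyl 5,5-dimethyl-2-oxo-1-(phenylselanyl)cyclohexane-1-carboxylate (racemic) | COC(=O)C1([Se]c2ccccc2)CC(C)(C)CCC1=O | intermediate
5 | methyl 5,5-dimethyl-2-oxo-1-(phenylseleninyl)cyclohexane-1-carboxylate (stereoisomer mixture) | COC(=O)C1([Se](=O)c2ccccc2)CC(C)(C)CCC1=O | intermediate
6 | methyl 3,3-dimethyl-6-oxocyclohex-1-ene-1-carboxylate | COC(=O)C1=CC(C)(C)CCC1=O | intermediate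
7 | allyltrimethylsilane | C=CC[Si](C)(C)C | starting material
8 | iodomethane | CI | starting material
9 | methyl (6R)-5,5-dimethyl-6-(prop-2-en-1-yl)-2-[(trimethylsilyl)oxy]cyclohex-1-ene-1-carboxylate | C=CC[C@@H]1C(C)(C)CCC(O[Si](C)(C)C)=C1C(=O)OC | intermediate
10 | methyl (1R,2R)-1,3,3-trimethyl-6-oxo-2-(prop-2-en-1-yl)cyclohexane-1-carboxylate | C=CC[C@@H]1C(C)(C)CCC(=O)[C@]1(C)C(=O)OC | intermediate
11 | methyl (1R,6R)-1,5,5-trimethyl-6-(prop-2-en-1-yl)-2-[(trifluoromethanesulfonyl)oxy]cyclohex-2-ene-1-carboxylate | C=CC[C@@H]1C(C)(C)CC=C(OS(=O)(=O)C(F)(F)F)[C@]1(C)C(=O)OC | intermediate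
12 | methyl (1S,6R)-1,5,5-trimethyl-6-(prop-2-en-1-yl)cyclohex-2-ene-1-carboxylate | C=CC[C@@H]1C(C)(C)CC=C[C@]1(C)C(=O)OC | intermediate
13 | [(1S,6R)-1,5,5-trimethyl-6-(prop-2-en-1-yl)cyclohex-2-en-1-yl]methanol | C=CC[C@@H]1C(C)(C)CC=C[C@]1(C)CO | intermediate
14 | (1S,6R)-1,5,5-trimethyl-6-(prop-2-en-1-yl)cyclohex-2-ene-1-carbaldehyde | C=CC[C@@H]1C(C)(C)CC=C[C@]1(C)C=O | intermediate
15 | 2-methyl-1-[(1S,6R)-1,5,5-trimethyl-6-(prop-2-en-1-yl)cyclohex-2-en-1-yl]prop-2-en-1-ol (both carbinol epimers) | C=CC[C@@H]1C(C)(C)CC=C[C@]1(C)C(O)C(C)=C | intermediate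
16 | 2-methyl-1-[(1S,6R)-1,5,5-trimethyl-6-(prop-2-en-1-yl)cyclohex-2-en-1-yl]prop-2-en-1-one | C=CC[C@@H]1C(C)(C)CC=C[C@]1(C)C(=O)C(C)=C | intermediate
17 | (4aR,8aS)-2,5,5,8a-tetramethyl-4a,5,6,8a-tetrahydronaphthalen-1(4H)-one | CC1=CC[C@@H]2C(C)(C)CC=C[C@]2(C)C1=O | intermediate
18 | lithium (4aR,8aS)-2,5,5,8a-tetramethyl-3,4,4a,5,6,8a-hexahydronaphthalen-1-olate | [Li+].CC=1CC[C@@H]2C(C)(C)CC=C[C@]2(C)C=1[O-] | intermediate
19 | (4aR,8aS)-2,5,5,8a-tetramethyl-3,4,4a,5,6,8a-hexahydronaphthalen-1-yl trifluoromethanesulfonate | CC=1CC[C@@H]2C(C)(C)CC=C[C@]2(C)C=1OS(=O)(=O)C(F)(F)F | intermediate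
20 | 5-bromovanillin (3-bromo-4-hydroxy-5-methoxybenzaldehyde) | COc1cc(C=O)cc(Br)c1O | starting material
21 | 3-bromo-4,5-dihydroxybenzaldehyde | O=Cc1cc(O)c(O)c(Br)c1 | intermediate
22 | 3-bromo-5-hydroxy-4-(methoxymethoxy)benzaldehyde | COCOc1c(O)cc(C=O)cc1Br | intermediate
23 | 3-(benzyloxy)-5-bromo-4-(methoxymethoxy)benzaldehyde | COCOc1c(OCc2ccccc2)cc(C=O)cc1Br | intermediate
24 | 2-[3-(benzyloxy)-5-bromo-4-(methoxymethoxy)phenyl]-1,3-dioxolane | COCOc1c(OCc2ccccc2)cc(C2OCCO2)cc1Br | intermediate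
25 | [3-(benzyloxy)-5-(1,3-dioxolan-2-yl)-2-(methoxymethoxy)phenyl]lithium | [Li]c1cc(C2OCCO2)cc(OCc2ccccc2)c1OCOC | intermediate
26 | 3-(benzyloxy)-5-(1,3-dioxolan-2-yl)-2-(methoxymethoxy)benzaldehyde | COCOc1c(OCc2ccccc2)cc(C2OCCO2)cc1C=O | intermediate
27 | [3-(benzyloxy)-5-(1,3-dioxolan-2-yl)-2-(methoxymethoxy)phenyl]methanol | COCOc1c(OCc2ccccc2)cc(C2OCCO2)cc1CO | intermediate
28 | [3-(benzyloxy)-5-(1,3-dioxolan-2-yl)-2-(methoxymethoxy)phenyl]methyl methanesulfonate | COCOc1c(OCc2ccccc2)cc(C2OCCO2)cc1COS(C)(=O)=O | intermediate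
29 | 2-[3-(benzyloxy)-5-(chloromethyl)-4-(methoxymethoxy)phenyl]-1,3-dioxolane | COCOc1c(OCc2ccccc2)cc(C2OCCO2)cc1CCl | intermediate
30 | {[3-(benzyloxy)-5-(1,3-dioxolan-2-yl)-2-(methoxymethoxy)phenyl]methyl}zinc chloride | COCOc1c(OCc2ccccc2)cc(C2OCCO2)cc1C[Zn]Cl | intermediate
31 | 2-[3-(benzyloxy)-4-(methoxymethoxy)-5-{[(4aR,8aS)-2,5,5,8a-tetramethyl-3,4,4a,5,6,8a-hexahydronaphthalen-1-yl]methyl}phenyl]-1,3-dioxolane | CC=1CC[C@@H]2C(C)(C)CC=C[C@]2(C)C=1Cc1cc(C3OCCO3)cc(OCc3ccccc3)c1OCOC | intermediate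
32 | 2-[3-(benzyloxy)-4-(methoxymethoxy)-5-{[(4aR,8aS)-2,5,5,8a-tetramethyl-3,4,4a,5,6,7,8,8a-octahydronaphthalen-1-yl]methyl}phenyl]-1,3-dioxolane | CC=1CC[C@@H]2C(C)(C)CCC[C@]2(C)C=1Cc1cc(C3OCCO3)cc(OCc3ccccc3)c1OCOC | intermediate
33 | 3-(benzyloxy)-4-hydroxy-5-{[(4aR,8aS)-2,5,5,8a-tetramethyl-3,4,4a,5,6,7,8,8a-octahydronaphthalen-1-yl]methyl}benzaldehyde | CC=1CC[C@@H]2C(C)(C)CCC[C@]2(C)C=1Cc1cc(C=O)cc(OCc3ccccc3)c1O | intermediate
34 | pyridinium 2-(benzyloxy)-4-formyl-6-{[(4aR,8aS)-2,5,5,8a-tetramethyl-3,4,4a,5,6,7,8,8a-octahydronaphthalen-1-yl]methyl}phenyl sulfate | CC=1CC[C@@H]2C(C)(C)CCC[C@]2(C)C=1Cc1cc(C=O)cc(OCc3ccccc3)c1OS(=O)(=O)[O-].c1cc[nH+]cc1 | intermediate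
35 | sodium 2-(benzyloxy)-4-formyl-6-{[(4aR,8aS)-2,5,5,8a-tetramethyl-3,4,4a,5,6,7,8,8a-octahydronaphthalen-1-yl]methyl}phenyl sulfate | CC=1CC[C@@H]2C(C)(C)CCC[C@]2(C)C=1Cc1cc(C=O)cc(OCc3ccccc3)c1OS(=O)(=O)[O-].[Na+] | intermediate
36 | sodium 2-(benzyloxy)-4-(hydroxymethyl)-6-{[(4aR,8aS)-2,5,5,8a-tetramethyl-3,4,4a,5,6,7,8,8a-octahydronaphthalen-1-yl]methyl}phenyl sulfate | CC=1CC[C@@H]2C(C)(C)CCC[C@]2(C)C=1Cc1cc(CO)cc(OCc3ccccc3)c1OS(=O)(=O)[O-].[Na+] | intermediate
37 | sodium 2-hydroxy-4-(hydroxymethyl)-6-{[(4aR,8aS)-2,5,5,8a-tetramethyl-3,4,4a,5,6,7,8,8a-octahydronaphthalen-1-yl]methyl}phenyl sulfate | CC=1CC[C@@H]2C(C)(C)CCC[C@]2(C)C=1Cc1cc(CO)cc(O)c1OS(=O)(=O)[O-].[Na+] | intermediate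
38 | 2-hydroxy-4-(hydroxymethyl)-6-{[(4aR,8aS)-2,5,5,8a-tetramethyl-3,4,4a,5,6,7,8,8a-octahydronaphthalen-1-yl]methyl}phenyl hydrogen sulfate | CC1=C(Cc2cc(CO)cc(O)c2OS(=O)(=O)O)[C@@]2(C)CCCC(C)(C)[C@H]2CC1 | target

**Step count**

Total steps: 25. Longest linear sequence: 17 (steps 1–11 and 20–25); the arene branch (steps 12–19) joins at step 20.

**Steps most likely to fail**

Step 3. Addition of the allylsilane to the β-carbon beside the gem-dimethyl group may be slow, so that a silyl-triflate-catalysed racemic pathway erodes the facial selectivity. The fallback gives up asymmetric catalysis for a racemic addition and a resolution. It sets out from 6: a TiCl4-promoted Hosomi–Sakurai addition of 7 (CH2Cl2, −78 °C) should give racemic methyl 3,3-dimethyl-6-oxo-2-(prop-2-en-1-yl)cyclohexane-1-carboxylate F1. Methylation with 8 (K2CO3, acetone) should give racemic methyl (1R*,2R*)-1,3,3-trimethyl-6-oxo-2-(prop-2-en-1-yl)cyclohexane-1-carboxylate F2, and preparative chromatography on a chiral stationary phase brings the route back at 10.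

Step 20. Oxidative addition and transmetalation at the tetrasubstituted triflate beside the quaternary carbon may be slower than protodemetalation and homocoupling of the benzylzinc reagent. The fallback reverses the polarity of the C9–C11 bond formation and sets out from 19.
- Carbonylation (Pd(OAc)2, 1,3-bis(diphenylphosphino)propane, CO 1 atm, MeOH, Et3N, DMF, 70 °C) should give methyl (4aR,8aS)-2,5,5,8a-tetramethyl-3,4,4a,5,6,8a-hexahydronaphthalene-1-carboxylate F3.
- i-Bu2AlH (CH2Cl2, −78 °C) then gives [(4aR,8aS)-2,5,5,8a-tetramethyl-3,4,4a,5,6,8a-hexahydronaphthalen-1-yl]methanol F4.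
- CBr4/PPh3 gives (4aR,8aS)-1-(bromomethyl)-2,5,5,8a-tetramethyl-3,4,4a,5,6,8a-hexahydronaphthalene F5.
- Aryllithium 25, made from 24 as in step 16, is turned with MgBr2·OEt2 into [3-(benzyloxy)-5-(1,3-dioxolan-2-yl)-2-(methoxymethoxy)phenyl]magnesium bromide F6.
- F6 is coupled with F5 under Li2CuCl4 catalysis (THF, −20 °C; SN2 at the primary allylic carbon, since the other allyl terminus is fully substituted), and the route comes back at 31.

Step 21. Hydrogen transfer from diimide to the ring A alkene beside the quaternary carbon may be slower than the disproportionation of diimide, which would leave the reduction incomplete. The fallback saturates ring A before the arene is attached and sets out from 17. Hydrogenation (H2 1 atm, Pd/C, EtOAc) of both alkenes should give (4aR,8aS)-2,5,5,8a-tetramethyl-3,4,4a,5,6,7,8,8a-octahydronaphthalen-1(2H)-one F7 as a mixture of C2 epimers. The ketone has one enolisable position, so LiN(i-Pr)2 (THF, −78 → 0 °C) and Comins' reagent should give (4aR,8aS)-2,5,5,8a-tetramethyl-3,4,4a,5,6,7,8,8a-octahydronaphthalen-1-yl trifluoromethanesulfonate F8. Negishi coupling of F8 with 30 under the conditions of step 20 brings the route back at 32, so no diimide step is needed.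

**Further compounds**

F1 | step 3 | racemic methyl 3,3-dimethyl-6-oxo-2-(prop-2-en-1-yl)cyclohexane-1-carboxylate (C1 epimers and enol) | C=CCC1C(C)(C)CCC(=O)C1C(=O)OC
F2 | step 3 | racemic methyl (1R*,2R*)-1,3,3-trimethyl-6-oxo-2-(prop-2-en-1-yl)cyclohexane-1-carboxylate | C=CC[C@@H]1C(C)(C)CCC(=O)[C@]1(C)C(=O)OC.C=CC[C@H]1C(C)(C)CCC(=O)[C@@]1(C)C(=O)OC
F3 | step 20 | methyl (4aR,8aS)-2,5,5,8a-tetramethyl-3,4,4a,5,6,8a-hexahydronaphthalene-1-carboxylate | CC=1CC[C@@H]2C(C)(C)CC=C[C@]2(C)C=1C(=O)OC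
F4 | step 20 | [(4aR,8aS)-2,5,5,8a-tetramethyl-3,4,4a,5,6,8a-hexahydronaphthalen-1-yl]methanol | CC=1CC[C@@H]2C(C)(C)CC=C[C@]2(C)C=1CO
F5 | step 20 | (4aR,8aS)-1-(bromomethyl)-2,5,5,8a-tetramethyl-3,4,4a,5,6,8a-hexahydronaphthalene | CC=1CC[C@@H]2C(C)(C)CC=C[C@]2(C)C=1CBr
F6 | step 20 | [3-(benzyloxy)-5-(1,3-dioxolan-2-yl)-2-(methoxymethoxy)phenyl]magnesium bromide | COCOc1c(OCc2ccccc2)cc(C2OCCO2)cc1[Mg]Br
F7 | step 21 | (4aR,8aS)-2,5,5,8a-tetramethyl-3,4,4a,5,6,7,8,8a-octahydronaphthalen-1(2H)-one (C2 epimers) | CC1CC[C@@H]2C(C)(C)CCC[C@]2(C)C1=O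
F8 | step 21 | (4aR,8aS)-2,5,5,8a-tetramethyl-3,4,4a,5,6,7,8,8a-octahydronaphthalen-1-yl trifluoromethanesulfonate | CC=1CC[C@@H]2C(C)(C)CCC[C@]2(C)C=1OS(=O)(=O)C(F)(F)F
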